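Target: peperomin C is (3S,4S)-4-[bis(3,4,5-trimethoxyphenyl)methyl]-3-methyldihydrofuran-2(3H)-one. The methyl and benzhydryl groups are trans. The benzhydryl carbon is not stereogenic because both aryl groups are the same.

## Retrosynthetic overview
1. Peperomin C 11 comes from reductive scission of the C1–C6 bond of the cyclopropane-fused lactone 9, and C3 is settled by equilibration to trans.
2. 9 comes from enantioselective intramolecular carbene cyclopropanation of diazopropanoate 8, which already holds every carbon of the target, the methyl group included.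
3. 8 comes from allylic alcohol 5 and ethyl 2-methylacetoacetate 6 by transesterification and deacylative diazo transfer.
4. 5 comes from two aryl Grignard units (from bromide 1) and methyl 3-hydroxypropanoate 2, followed by dehydration.
5. Ring order: both arenes are bought. The lactone (ring A) and the cyclopropane (ring B) close together in step 3, and ring B is opened again in step 4.

Assumption: Rh2(4S-MPPIM)4 (MPPIM = methyl 2-oxo-1-(3-phenylpropanoyl)imidazolidine-4-carboxylate) attacks the same alkene face as it does in prenyl-type allylic diazo esters, which gives 9 as drawn. If the measured sense is opposite, the 4R catalyst is used and nothing else changes.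

## Route

Step 1
Reactants: 1 5-bromo-1,2,3-trimethoxybenzene; 2 methyl 3-hydroxypropanoate
Product: 5 3,3-bis(3,4,5-trimethoxyphenyl)prop-2-en-1-ol, via arylmagnesium bromide 3 (not isolated), via tertiary diol 4 (not isolated)
Conditions: 1 (3.3 equiv), Mg, THF, reflux; then 2 (1.0 equiv), 0 °C to rt; then 1 M aq. HCl, THF, rt
Reagents that add atoms: none
Why: Double Grignard addition to an ester followed by E1 dehydration: one equivalent of 3 deprotonates the free hydroxyl, two more add to the ester to give the doubly benzylic tertiary alcohol 4, and 4 ionises readily in dilute acid because of its two electron-rich rings and loses a proton to give the conjugated 1,1-diarylalkene 5, with no alkene geometry and no stereocentre because the aryl groups are identical.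

Step 2
Reactants: 5 3,3-bis(3,4,5-trimethoxyphenyl)prop-2-en-1-ol; 6 ethyl 2-methyl-3-oxobutanoate
Product: 8 3,3-bis(3,4,5-trimethoxyphenyl)prop-2-en-1-yl 2-diazopropanoate, via keto ester 7 (not isolated)
Conditions: 6 (1.2 equiv), DMAP (0.3 equiv), 4 Å MS, PhMe, reflux; concentrate under high vacuum; then p-ABSA (1.3 equiv), DBU (1.5 equiv), MeCN, 0 °C to rt
Reagents that add atoms: 4-acetamidobenzenesulfonyl azide (p-ABSA), CC(=O)Nc1ccc(cc1)S(=O)(=O)N=[N+]=[N-]
Why: DMAP-catalysed transesterification of an enolisable beta-keto ester (through its acylketene) followed by Regitz deacylative diazo transfer: the DBU enolate of 7 attacks the terminal azide nitrogen and the acetyl group migrates to the sulfonamide nitrogen, which leaves the alpha-methyl diazo ester 8 under basic conditions that the ionisable diarylallyl ester tolerates, and the labile centre of 7 is erased.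

Step 3 (key step)
Reactants: 8 3,3-bis(3,4,5-trimethoxyphenyl)prop-2-en-1-yl 2-diazopropanoate
Product: 9 (1S,5S)-1-methyl-6,6-bis(3,4,5-trimethoxyphenyl)-3-oxabicyclo[3.1.0]hexan-2-one
Conditions: Rh2(4S-MPPIM)4 (1 mol %), CH2Cl2, reflux, 8 added by syringe pump over 10 h; recrystallise to raise the ee
Reagents that add atoms: none
Why: Doyle-type enantioselective intramolecular carbene cyclopropanation with a chiral dirhodium carboxamidate: after loss of N2 the electrophilic carbene carbon adds to the electron-rich 1,1-diarylalkene in the tether faster than it suffers 1,2-hydride shift (allylic diazopropanoates are a known substrate class for these catalysts), so the gamma-lactone and the cyclopropane close in one operation, the tether enforces cis fusion, and the 4S ligand set selects the alkene face that gives 5S (the future C4), with C1 following from the ring constraint.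

Step 4
Reactants: 9 (1S,5S)-1-methyl-6,6-bis(3,4,5-trimethoxyphenyl)-3-oxabicyclo[3.1.0]hexan-2-one
Product: 11 peperomin C, via cis epimer 10 (not isolated)
Conditions: H2 (4 atm), 10% Pd/C, EtOAc–EtOH, rt; filter; then DBU (0.5 equiv), PhMe, reflux
Reagents that add atoms: none
Why: Catalytic hydrogenolysis of a donor–acceptor cyclopropane followed by thermodynamic epimerisation: the C1–C6 bond is doubly benzylic at one end and alpha to the carbonyl at the other and is the weakest and most strained bond (the same bond breaks in 2-arylcyclopropanecarboxylates), so H2 adds across it and leaves C5 (lactone C4, S) untouched, retentive delivery of H at C1 gives 11 directly, and any 3-epimer 10 is converted by DBU enolisation into the more stable trans (3S,4S) isomer with methyl and benzhydryl on opposite faces.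

## Compound list
1 | 5-bromo-1,2,3-trimethoxybenzene | COc1cc(Br)cc(OC)c1OC | starting material
2 | methyl 3-hydroxypropanoate | COC(=O)CCO | starting material
3 | (3,4,5-trimethoxyphenyl)magnesium bromide | COc1cc([Mg]Br)cc(OC)c1OC | intermediate
4 | 1,1-bis(3,4,5-trimethoxyphenyl)propane-1,3-diol | COc1cc(cc(OC)c1OC)C(O)(CCO)c1cc(OC)c(OC)c(OC)c1 | intermediate
5 | 3,3-bis(3,4,5-trimethoxyphenyl)prop-2-en-1-ol | COc1cc(cc(OC)c1OC)C(=CCO)c1cc(OC)c(OC)c(OC)c1 | intermediate
6 | ethyl 2-methyl-3-oxobutanoate (racemic) | CCOC(=O)C(C)C(C)=O | starting material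
7 | 3,3-bis(3,4,5-trimethoxyphenyl)prop-2-en-1-yl 2-methyl-3-oxobutanoate (racemic, labile centre) | COc1cc(cc(OC)c1OC)C(=CCOC(=O)C(C)C(C)=O)c1cc(OC)c(OC)c(OC)c1 | intermediate
8 | 3,3-bis(3,4,5-trimethoxyphenyl)prop-2-en-1-yl 2-diazopropanoate | COc1cc(cc(OC)c1OC)C(=CCOC(=O)C(C)=[N+]=[N-])c1cc(OC)c(OC)c(OC)c1 | intermediate
9 | (1S,5S)-1-methyl-6,6-bis(3,4,5-trimethoxyphenyl)-3-oxabicyclo[3.1.0]hexan-2-one | C[C@]12C(=O)OC[C@H]1C2(c3cc(OC)c(OC)c(OC)c3)c4cc(OC)c(OC)c(OC)c4 | intermediate
10 | (3R,4S)-4-[bis(3,4,5-trimethoxyphenyl)methyl]-3-methyldihydrofuran-2(3H)-one (cis epimer) | COc1cc(C(c2cc(OC)c(OC)c(OC)c2)[C@@H]2COC(=O)[C@@H]2C)cc(OC)c1OC | intermediate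
11 | peperomin C, (3S,4S)-4-[bis(3,4,5-trimethoxyphenyl)methyl]-3-methyldihydrofuran-2(3H)-one | COc1cc(C(c2cc(OC)c(OC)c(OC)c2)[C@@H]2COC(=O)[C@H]2C)cc(OC)c1OC | target

## Step count and risks
Total step count: 4. Longest linear sequence: 4 (1 → 5 → 8 → 9 → 11).

**Step 3** is the most likely to fail. The methyl-bearing carbene may undergo 1,2-hydride shift to the acrylate, may add slowly to the hindered trisubstituted alkene, or may give an ee too low to upgrade.

The fallback sets out from 5 and comes back at 11. It removes the beta-hydrogens from the carbene and installs the methyl group last.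
- 5 is acylated with bromoacetyl bromide and NaHCO3 in MeCN to give 3,3-bis(3,4,5-trimethoxyphenyl)prop-2-en-1-yl bromoacetate F1.
- N,N'-ditosylhydrazine and DBU in THF convert it into 3,3-bis(3,4,5-trimethoxyphenyl)prop-2-en-1-yl diazoacetate F2.
- Rh2(5S-MEPY)4 (MEPY = methyl 2-oxopyrrolidine-5-carboxylate) in refluxing CH2Cl2 closes both rings to (1S,5R)-6,6-bis(3,4,5-trimethoxyphenyl)-3-oxabicyclo[3.1.0]hexan-2-one F3. Prenyl-type diazoacetates are the best substrates for this catalyst.
- Hydrogenolysis with H2 and Pd/C gives (R)-4-[bis(3,4,5-trimethoxyphenyl)methyl]dihydrofuran-2(3H)-one F4.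
- LDA then MeI in THF at −78 °C alkylates the enolate anti to the benzhydryl group and gives 11.

**Step 4** is the next risk. The catalyst surface may not reach the fully substituted C1–C6 bond, or it may cut C5–C6 instead.

The fallback sets out from 9 and comes back at 11. It replaces surface hydrogenolysis by ionic hydrogenation with BF3·OEt2 and a large excess of Et3SiH in CH2Cl2 at −78 °C.
- Lewis acid on the lactone carbonyl can heterolyse only the push–pull C1–C6 bond.
- The resulting bis(aryl)carbenium ion is trapped by hydride, and work-up protonates C3.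
- The 10/11 mixture is equilibrated with DBU as in the main route.
- The low temperature and excess silane are needed so that hydride capture outruns proton loss from C4, which would erode the ee.
- This fallback makes no compound outside the list (F0).

**Step 1** is the third risk. Enolisation or retro-aldol loss may occur at the beta-alkoxide ketone stage, and acid may ionise 5 further to ethers.

The fallback sets out from 1 and comes back at 5. It builds the diarylalkene by C–H arylation rather than carbonyl addition.
- Methyl acrylate (C=CC(=O)OC) and 1 (2.2 equiv) react with Pd(OAc)2, P(o-tol)3, NaOAc and n-Bu4NBr in DMF at 130 °C.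
- The first Mizoroki–Heck reaction gives methyl (E)-3-(3,4,5-trimethoxyphenyl)prop-2-enoate F5.
- A second Heck arylation gives methyl 3,3-bis(3,4,5-trimethoxyphenyl)prop-2-enoate F6.
- DIBAL-H in CH2Cl2 at −78 °C reduces F6 to 5.

## Further compounds
F1 | step 3 | 3,3-bis(3,4,5-trimethoxyphenyl)prop-2-en-1-yl bromoacetate | COc1cc(cc(OC)c1OC)C(=CCOC(=O)CBr)c1cc(OC)c(OC)c(OC)c1
F2 | step 3 | 3,3-bis(3,4,5-trimethoxyphenyl)prop-2-en-1-yl diazoacetate | COc1cc(cc(OC)c1OC)C(=CCOC(=O)C=[N+]=[N-])c1cc(OC)c(OC)c(OC)c1
F3 | step 3 | (1S,5R)-6,6-bis(3,4,5-trimethoxyphenyl)-3-oxabicyclo[3.1.0]hexan-2-one | O=C1OC[C@@H]2[C@H]1C2(c3cc(OC)c(OC)c(OC)c3)c4cc(OC)c(OC)c(OC)c4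
F4 | step 3 | (R)-4-[bis(3,4,5-trimethoxyphenyl)methyl]dihydrofuran-2(3H)-one | COc1cc(C(c2cc(OC)c(OC)c(OC)c2)[C@@H]2COC(=O)C2)cc(OC)c1OC
F0 | step 4 | none | none
F5 | step 1 | methyl (E)-3-(3,4,5-trimethoxyphenyl)prop-2-enoate | COC(=O)/C=C/c1cc(OC)c(OC)c(OC)c1
F6 | step 1 | methyl 3,3-bis(3,4,5-trimethoxyphenyl)prop-2-enoate | COC(=O)C=C(c1cc(OC)c(OC)c(OC)c1)c1cc(OC)c(OC)c(OC)c1
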